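Early in the south-west run side product lags links, 2 % against 36 % at 5.00 min, so treat links as its source and ask how its rate depends on [links].

| setting | south | north-west | south-east | south-west | dawn | autumn | noon | summer | dusk | winter |
|---|---|---|---|---|---|---|---|---|---|---|
| first end groups | 29 mM | 14 mM | 22 mM | 29 mM | 29 mM | 29 mM (fed, over 2.5 min) | 29 mM (fed, over 25 min) | 29 mM | 29 mM | 29 mM (fed, over 25 min) |
| second end groups | 29.6 mM | 29.6 mM | 29.6 mM | 44 mM | 29.6 mM | 29.6 mM | 29.6 mM | 29.6 mM (in portions, 4, over 25 min) | 29.6 mM (fed, over 25 min) | 29.6 mM |
| temperature | −15 °C | 0 °C | −15 °C | 0 °C |  | 0 °C | 0 °C | 0 °C | 0 °C |  |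
| remark | run made earlier | run made earlier | run made earlier | run made earlier | everything together at the start at −30 °C, warmed to 0 °C at 25 min | all else is in the flask from the start; the feed brings no volume worth counting | all else is in the flask from the start; the feed brings no volume worth counting | first portion at the start, last at 25 min | all else is in the flask from the start; the feed brings no volume worth counting | the addition at −30 °C, then warmed to 0 °C; the feed brings no volume worth counting |
| time |  |  |  |  | 40 min | 40 min | 40 min | 40 min | 40 min | 40 min |

| run | time / min | side product / % | links / % |
|---|---|---|---|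
| south | 6.00 | 0 | 14 |
| south | 15.0 | 2 | 23 |
| south | 30.0 | 1 | 30 |
| south | 50.0 | 7 | 34 |
| north-west | 5.00 | 1 | 25 |
| north-west | 15.0 | 10 | 44 |
| north-west | 25.0 | 17 | 44 |
| north-west | 40.0 | 32 | 40 |
| south-east | 20.0 | 2 | 26 |
| south-east | 40.0 | 3 | 38 |
| south-east | 60.0 | 9 | 37 |
| south-east | 80.0 | 12 | 40 |
| south-west | 5.00 | 2 | 36 |
| south-west | 15.0 | 18 | 41 |
| south-west | 25.0 | 37 | 33 |
| south-west | 40.0 | 52 | 24 |

(readings scatter by 1.5 percentage points)



- which flask leads in amount of side product, in percent of the first end groups charged ("all alike" within 1.5 percentage points) (dawn / autumn / noon / summer / dusk / winter / all alike)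
- how much side product is there at the end, in percent of the first end groups charged: dawn
- how much side product is there at the end, in percent of the first end groups charged: autumn
- how much side product is there at the end, in percent of the first end groups charged: noon
- how much side product is there at the end, in percent of the first end groups charged: summer
- how much side product is there at the end, in percent of the first end groups charged: dusk
- how much side product is there at the end, in percent of the first end groups charged: winter

1. Take the two runs at 0 °C, from 15.0 min to 40.0 min. North-west makes side product at 0.123 mM/min on a mean [links] of 5.88 mM. South-west makes it at 0.394 mM/min on 9.43 mM.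

2. Divide by [links] and south-west comes out at twice north-west, so across these two runs the rate doesn't go simply with [links]. Divide by [links] squared and you read 0.00356 /mM/min and 0.00444 /mM/min. Keep their mean, 0.00400 /mM/min: κ, the rate of side product per [links] squared at 0 °C, an apparent second-order rate constant, read with the scatter of its readings.

3. Bet on autumn: its charge is in by 2.5 min, sooner than the 25 min of noon, summer and dusk, and dawn and winter start at −30 °C.

4. Bound it from above: south-west has autumn's first end groups and more second, so its 52 % is your ceiling.

5. Bound it from below: north-west has the same second end groups and fewer first, so its 4.48 mM is your floor, 15.4 % of autumn's charge.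

6. Tighten: run each mean [links] through κ for the 37.5 min after the feed. That gives 17.9 % to 46.0 %. My figure takes the middle [links], 7.65 mM, and gives 30.3 %.

7. The forecast names autumn at 21 % (16 % to 29 %), inside my bracket and below my figure, and gives dawn 10.5 %, noon 19 %, summer 18 %, dusk 16.5 % and winter 9.5 %, with the words “Slow feeds give a little less because links build later”.

8. The flask gives autumn the lead at 36.5 %, inside the bracket and above my figure. Dawn gives 17.0 %, noon 25.2 %, summer 25.3 %, dusk 25.7 % and winter 13.9 %.

    links + by-product → side product (k = 0.0600 /M/s, Ea = 61.0 kJ/mol)
    first end groups + second end groups ⇌ links + by-product (K = 2.90, k = 0.0760 /M/s, Ea = 36.0 kJ/mol, ΔH = −19.0 kJ/mol)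
    second end groups + links → over-reaction product (k = 0.00490 /M/s, Ea = 43.0 kJ/mol)
    second end groups ⇌ dormant form (K = 0.970, k = 0.0230 /s, Ea = 67.0 kJ/mol, ΔH = −34.0 kJ/mol)
    (constants at 0 °C)

To make 36.5 %, autumn needs a mean [links] of 8.40 mM under κ, and it holds 7.59 mM at 40.0 min. Now take the neighbour, winter left until 1.5 h. Its links fall from 34.1 % at 40.0 min to 18.5 % at the later reading, a mean of 7.63 mM. Over those 50.0 min at 0 °C, κ adds 40 percentage points to winter's 13.9 %, which makes 53.9 %. The neighbour flask holds 52.6 % side product.

Readings and results stem from a simulated flask from invented constants.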